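**Retrosynthetic overview**
1. Target 12 ⇐ removal of the two MOM ethers from 11.
2. C3–OH ⇐ trans-selective enolate hydroxylation of the 6-geranylflavanone 9 (flavanone 3-hydroxylase mimic).
3. C6–geranyl ⇐ ortho-C-geranylation of flavanone 7 directed by the chelated 5-OH (prenyltransferase mimic). The ring is already closed at this point, so no 6-/8-isomer question arises.
4. C ring (the only ring formed; A and B rings are bought) ⇐ catalytic enantioselective 6-endo oxa-Michael closure of the 2',6'-dihydroxychalcone 6 to (2S)-7 (chalcone isomerase mimic).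
5. Chalcone 6 ⇐ Claisen–Schmidt condensation of mono-MOM phloroacetophenone 2 with MOM-isovanillin 4.

Assumption: the quinidine-derived thiourea in step 4 is taken to give the (2S)-flavanone; if the sense is the opposite, its quinine-derived pseudoenantiomer is used under the same conditions.

**Route**

Step 1
Reactants: 1 2,4,6-trihydroxyacetophenone
Product: 2 1-[2,6-dihydroxy-4-(methoxymethoxy)phenyl]ethan-1-one
Conditions: MOMCl (1.05 equiv), i-Pr2NEt (1.2 equiv), THF/CH2Cl2, 0 °C, 2 h
Reagents that add atoms: chloromethyl methyl ether (MOMCl), COCCl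
Why: Williamson-type O-alkylation; the 4-OH is the most acidic hydroxyl and the only one not held in the hydrogen bond to the acetyl group, so one equivalent of the hard electrophile reacts there (some bis-ether is removed by chromatography).

Step 2
Reactants: 3 isovanillin (3-hydroxy-4-methoxybenzaldehyde)
Product: 4 4-methoxy-3-(methoxymethoxy)benzaldehyde
Conditions: MOMCl (1.2 equiv), i-Pr2NEt (1.5 equiv), CH2Cl2, 0 °C → rt
Reagents that add atoms: chloromethyl methyl ether (MOMCl), COCCl
Why: Standard phenol O-alkylation (MOM ether formation) that masks the 3-OH for the basic condensation and for the later phenol-directed geranylation.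

Step 3
Reactants: 2 1-[2,6-dihydroxy-4-(methoxymethoxy)phenyl]ethan-1-one + 4 4-methoxy-3-(methoxymethoxy)benzaldehyde
Product: 6 (E)-1-[2,6-dihydroxy-4-(methoxymethoxy)phenyl]-3-[4-methoxy-3-(methoxymethoxy)phenyl]prop-2-en-1-one, via aldol adduct 5 (not isolated)
Conditions: KOH (50% aq, excess), EtOH, 0 °C → rt, 48 h, N2; pour onto ice/1 M HCl to pH 5, crystallise cold
Reagents that add atoms: none
Why: Claisen–Schmidt (aldol) condensation in which E1cB dehydration of the aldol gives the conjugated E-enone; in strong base the product stays as the ring-open chalcone phenolate, and cold acidification gives 6 before it can close.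

Step 4
Reactants: 6 (E)-1-[2,6-dihydroxy-4-(methoxymethoxy)phenyl]-3-[4-methoxy-3-(methoxymethoxy)phenyl]prop-2-en-1-one
Product: 7 (2S)-5-hydroxy-7-(methoxymethoxy)-2-[4-methoxy-3-(methoxymethoxy)phenyl]chroman-4-one
Conditions: quinidine-derived 9-epi-amino 3,5-bis(trifluoromethyl)phenyl thiourea (10 mol%), toluene, –20 °C, 48–72 h; cold filtration through SiO2 to remove the catalyst; one recrystallisation
Reagents that add atoms: none
Why: Proposed new method: chalcone-isomerase-like 6-endo-trig intramolecular oxa-Michael addition in which the quinuclidine nitrogen acts as general base on the non-chelated ortho-OH (the two ortho-OH groups are equivalent, so either closure gives 7) while the thiourea hydrogen-bonds the enone carbonyl, so the phenol adds to one face of the s-cis enone inside the chiral pocket and sets C2 as (S); low temperature and a non-polar solvent suppress the uncatalysed racemic closure and the retro-Michael path, and the 5-OH···O=C4 hydrogen bond formed in the product makes the closure effectively irreversible; closest known reaction type: cinchona-alkaloid- and cinchona-thiourea-catalysed asymmetric oxa-Michael cyclisation of 2'-hydroxychalcones (unactivated and α-carboxylate-activated) to flavanones.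

Step 5
Reactants: 7 (2S)-5-hydroxy-7-(methoxymethoxy)-2-[4-methoxy-3-(methoxymethoxy)phenyl]chroman-4-one + 8 geraniol [(2E)-3,7-dimethylocta-2,6-dien-1-ol]
Product: 9 (2S)-6-[(2E)-3,7-dimethylocta-2,6-dien-1-yl]-5-hydroxy-7-(methoxymethoxy)-2-[4-methoxy-3-(methoxymethoxy)phenyl]chroman-4-one
Conditions: geraniol (1.5 equiv), acidic Al2O3 (Brockmann I), ClCH2CH2Cl, reflux, 18 h, N2
Reagents that add atoms: none
Why: Alumina-directed ortho-allylation of a phenol with an allylic alcohol (surface-templated Friedel–Crafts alkylation); the 5-OH/4-C=O chelate anchors 7 on the alumina beside adsorbed geraniol, so the geranyl group is delivered to C6, the only carbon ortho to a free OH, with the E-olefin retained and C8 (flanked only by ethers) untouched; no new stereocentre is formed.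

Step 6
Reactants: 9 (2S)-6-[(2E)-3,7-dimethylocta-2,6-dien-1-yl]-5-hydroxy-7-(methoxymethoxy)-2-[4-methoxy-3-(methoxymethoxy)phenyl]chroman-4-one
Product: 11 (2R,3R)-6-[(2E)-3,7-dimethylocta-2,6-dien-1-yl]-3,5-dihydroxy-7-(methoxymethoxy)-2-[4-methoxy-3-(methoxymethoxy)phenyl]chroman-4-one, via disodium dianion 10 (not isolated)
Conditions: NaHMDS (2.3 equiv), THF, –78 °C, 45 min; Davis oxaziridine (1.3 equiv), –78 °C, 1 h; AcOH, –78 °C → rt
Reagents that add atoms: trans-3-phenyl-2-(phenylsulfonyl)oxaziridine (Davis oxaziridine), O=S(=O)(c1ccccc1)N1OC1c1ccccc1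
Why: Davis α-hydroxylation of a ketone enolate (flavanone 3-hydroxylase mimic); two equivalents of base give the 5-phenoxide/C3-enolate dianion and the N-sulfonyloxaziridine transfers oxygen to the enolate face anti to the C2 aryl group, giving the 2,3-trans ketol, i.e. (2R,3R) (C2 is spatially unchanged; its descriptor changes only because C3 now outranks the aryl group), while the trisubstituted alkenes and MOM ethers are inert at –78 °C.

Step 7
Reactants: 11 (2R,3R)-6-[(2E)-3,7-dimethylocta-2,6-dien-1-yl]-3,5-dihydroxy-7-(methoxymethoxy)-2-[4-methoxy-3-(methoxymethoxy)phenyl]chroman-4-one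
Product: 12 4'-O-methyldiplacol [(2R,3R)-6-[(2E)-3,7-dimethylocta-2,6-dien-1-yl]-3,5,7-trihydroxy-2-(3-hydroxy-4-methoxyphenyl)chroman-4-one]
Conditions: conc. HCl (cat.), MeOH, rt, 12 h
Reagents that add atoms: none
Why: Acid-catalysed acetal exchange (MOM ether methanolysis) frees the 7- and 3'-phenols at room temperature without cyclising the geranyl chain, cleaving the 4'-OMe or disturbing the trans-ketol stereocentres.

**Compound list**
1 | 2,4,6-trihydroxyacetophenone | CC(=O)c1c(O)cc(O)cc1O | starting material
2 | 1-[2,6-dihydroxy-4-(methoxymethoxy)phenyl]ethan-1-one | CC(=O)c1c(O)cc(OCOC)cc1O | intermediate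
3 | isovanillin (3-hydroxy-4-methoxybenzaldehyde) | COc1ccc(C=O)cc1O | starting material
4 | 4-methoxy-3-(methoxymethoxy)benzaldehyde | COCOc1cc(C=O)ccc1OC | intermediate
5 | 1-[2,6-dihydroxy-4-(methoxymethoxy)phenyl]-3-hydroxy-3-[4-methoxy-3-(methoxymethoxy)phenyl]propan-1-one (racemic aldol adduct, not isolated) | COCOc1cc(O)c(C(=O)CC(O)c2ccc(OC)c(OCOC)c2)c(O)c1 | intermediate
6 | (E)-1-[2,6-dihydroxy-4-(methoxymethoxy)phenyl]-3-[4-methoxy-3-(methoxymethoxy)phenyl]prop-2-en-1-one | COCOc1cc(O)c(C(=O)/C=C/c2ccc(OC)c(OCOC)c2)c(O)c1 | intermediate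
7 | (2S)-5-hydroxy-7-(methoxymethoxy)-2-[4-methoxy-3-(methoxymethoxy)phenyl]chroman-4-one | COc1ccc([C@H]2Oc3cc(OCOC)cc(O)c3C(=O)C2)cc1OCOC | intermediate
8 | geraniol [(2E)-3,7-dimethylocta-2,6-dien-1-ol] | OC/C=C(\C)CCC=C(C)C | starting material
9 | (2S)-6-[(2E)-3,7-dimethylocta-2,6-dien-1-yl]-5-hydroxy-7-(methoxymethoxy)-2-[4-methoxy-3-(methoxymethoxy)phenyl]chroman-4-one | COc1ccc([C@H]2Oc3cc(OCOC)c(C/C=C(\C)CCC=C(C)C)c(O)c3C(=O)C2)cc1OCOC | intermediate
10 | disodium (2S)-6-geranyl-7-(methoxymethoxy)-2-[4-methoxy-3-(methoxymethoxy)phenyl]-2H-chromene-4,5-diolate (C3-enolate/5-phenoxide dianion of 9, not isolated) | [Na+].[Na+].COc1ccc([C@H]2Oc3cc(OCOC)c(C/C=C(\C)CCC=C(C)C)c([O-])c3C([O-])=C2)cc1OCOC | intermediate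
11 | (2R,3R)-6-[(2E)-3,7-dimethylocta-2,6-dien-1-yl]-3,5-dihydroxy-7-(methoxymethoxy)-2-[4-methoxy-3-(methoxymethoxy)phenyl]chroman-4-one | COc1ccc([C@H]2Oc3cc(OCOC)c(C/C=C(\C)CCC=C(C)C)c(O)c3C(=O)[C@@H]2O)cc1OCOC | intermediate
12 | 4'-O-methyldiplacol | COc1ccc([C@H]2Oc3cc(O)c(C/C=C(\C)CCC=C(C)C)c(O)c3C(=O)[C@@H]2O)cc1O | target

**Step count and risks**

Total step count: 7. Longest linear sequence: 6 steps (1 → 2 → 6 → 7 → 9 → 11 → 12; steps 1, 3, 4, 5, 6, 7).

The three steps most likely to fail:

Step 4 (enantioselective oxa-Michael closure). The risk is modest ee, because 2',6'-dihydroxychalcones also close without catalyst and the closure is reversible under base. The fallback sets out from 6 and comes back at 7. Chalcone 6 is closed under thermodynamic control (NaOAc, EtOH, reflux) to the racemic flavanone F1. F1 is resolved by preparative chiral SFC on an amylose phase into 7 and the (2R)-enantiomer F2. F2 is reopened to the chalcone phenolate with aqueous KOH, acidified cold to 6 and recycled, so the unwanted antipode is not lost.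

Step 5 (alumina-directed C6 geranylation). The risks are sluggish reaction of the chelated phenol, partial MOM loss on the acidic surface (which would open C8 to attack) and acid-induced erosion of the C2 configuration through the p-methoxybenzylic C–O bond. The fallback sets out from 7 and comes back at 9, and replaces the Friedel–Crafts step by halogenation and cross-coupling under neutral conditions. BnMe3N·ICl2/CaCO3 in CH2Cl2–MeOH iodinates ortho to the chelated 5-OH to give the 6-iodoflavanone F3. Stille coupling of F3 with tributyl(geranyl)stannane F4 (one step from geranyl chloride and Bu3SnLi) using Pd2(dba)3/AsPh3 in DMF at 60 °C gives 9 with the linear E-geranyl group.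

Step 6 (dianion hydroxylation). The risks are incomplete second deprotonation next to the phenoxide, retro-oxa-Michael opening of the dianion (chalcone formation and loss of C2 integrity) and addition of the enolate to the sulfonimine by-product. The fallback sets out from 7 and comes back at 11, and changes the order of events so that the oxidation is done before any alkene is present. TMSOTf/Et3N in CH2Cl2 converts 7 into the bis-trimethylsilyl enol ether F5. Rubottom oxidation of F5 with dimethyldioxirane at –40 °C, attacking anti to the C2 aryl group, followed by aqueous citric acid gives the (2R,3R)-dihydroflavonol F6. F6 is then geranylated at C6 with geraniol on acidic alumina as in step 5 to give 11.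

**Further compounds**
F1 | step 4 | rac-5-hydroxy-7-(methoxymethoxy)-2-[4-methoxy-3-(methoxymethoxy)phenyl]chroman-4-one | COc1ccc(C2Oc3cc(OCOC)cc(O)c3C(=O)C2)cc1OCOC
F2 | step 4 | (2R)-5-hydroxy-7-(methoxymethoxy)-2-[4-methoxy-3-(methoxymethoxy)phenyl]chroman-4-one | COc1ccc([C@@H]2Oc3cc(OCOC)cc(O)c3C(=O)C2)cc1OCOC
F3 | step 5 | (2S)-5-hydroxy-6-iodo-7-(methoxymethoxy)-2-[4-methoxy-3-(methoxymethoxy)phenyl]chroman-4-one | COc1ccc([C@H]2Oc3cc(OCOC)c(I)c(O)c3C(=O)C2)cc1OCOC
F4 | step 5 | tributyl[(2E)-3,7-dimethylocta-2,6-dien-1-yl]stannane | CCCC[Sn](CCCC)(CCCC)C/C=C(\C)CCC=C(C)C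
F5 | step 6 | (2S)-7-(methoxymethoxy)-2-[4-methoxy-3-(methoxymethoxy)phenyl]-4,5-bis(trimethylsilyloxy)-2H-chromene | COc1ccc([C@H]2Oc3cc(OCOC)cc(O[Si](C)(C)C)c3C(O[Si](C)(C)C)=C2)cc1OCOC
F6 | step 6 | (2R,3R)-3,5-dihydroxy-7-(methoxymethoxy)-2-[4-methoxy-3-(methoxymethoxy)phenyl]chroman-4-one | COc1ccc([C@H]2Oc3cc(OCOC)cc(O)c3C(=O)[C@@H]2O)cc1OCOC
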